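The synthesis rests on reading the C7≡C8 triple bond, which joins the sp2 carbon C6 of ring A to the sp2 chain carbon C9, as the carbonyl carbon of a divinyl ketone plus one inserted carbon. In one operation lithiated trimethylsilyldiazomethane converts the hindered ketone into an alkylidene carbene whose 1,2-alkenyl shift forms C7≡C8 and C8–C9. The precursor is the cross-conjugated ring A dienone (C6–C7(=O)–C9), bis-silylated at O3 and O11, assembled by CrCl2/NiCl2 coupling of an enol triflate with a C5 enal. The C15 salt then meets the C10 dialdehyde and a ring B diol C15 salt (asymmetric epoxidation, anti hydrolysis) in two Wittig reactions.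

Key step: step 8

Remark: carotenoid locants are used throughout, unprimed for the acetylenic half (ring A) and primed for the diol half (ring B); compounds 1, 7, 8, 13, 21, 24, 28 and 32 are taken as commercial.

Step 1
Reactants: 1 ketoisophorone
Product: 2 (6R)-2,2,6-trimethylcyclohexane-1,4-dione
Conditions: ene-reductase OYE2 (old yellow enzyme of baker's yeast), NADP+ (cat.), glucose dehydrogenase, D-glucose, phosphate buffer pH 7, 30 °C
Reagents that add atoms: none
Why: Enzymatic asymmetric conjugate reduction, in which the flavoprotein delivers hydride to the unsubstituted alkene carbon and a proton to the methyl-bearing carbon, the established way to set that centre as R.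

Step 2
Reactants: 2 (6R)-2,2,6-trimethylcyclohexane-1,4-dione
Product: 3 (4R,6R)-4-hydroxy-2,2,6-trimethylcyclohexan-1-one
Conditions: LiBH(s-Bu)3 (1.05 equiv), THF, −78 °C; then pH 7 buffer
Reagents that add atoms: none
Why: Diastereoselective hydride reduction, in which the bulky borohydride attacks only the unhindered C4 carbonyl (C1 lies between a quaternary and a tertiary carbon) from the equatorial side, away from the axial C2 methyl group, so the new 4R carbinol centre is set trans to the C6 methyl group by substrate control.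

Step 3
Reactants: 3 (4R,6R)-4-hydroxy-2,2,6-trimethylcyclohexan-1-one
Product: 4 (4R,6R)-4-[(tert-butyldimethylsilyl)oxy]-2,2,6-trimethylcyclohexan-1-one
Conditions: TBSCl, imidazole, DMF, rt
Reagents that add atoms: tert-butyldimethylsilyl chloride, CC(C)(C)[Si](C)(C)Cl
Why: Silyl ether formation under imidazole catalysis protects the secondary alcohol under conditions too mild to epimerise C6.

Step 4
Reactants: 4 (4R,6R)-4-[(tert-butyldimethylsilyl)oxy]-2,2,6-trimethylcyclohexan-1-one
Product: 6 (4R)-4-[(tert-butyldimethylsilyl)oxy]-2,6,6-trimethylcyclohex-1-en-1-yl trifluoromethanesulfonate, via lithium enolate 5 (not isolated)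
Conditions: LiN(i-Pr)2, THF, −78 → 0 °C; then PhNTf2, −78 °C → rt
Reagents that add atoms: N-phenylbis(trifluoromethanesulfonimide), O=S(=O)(N(c1ccccc1)S(=O)(=O)C(F)(F)F)C(F)(F)F
Why: Enol triflate formation, in which the amide base removes the only α-hydrogen (C6–H) to give the tetrasubstituted enolate 5 that is triflated on oxygen, erasing the C6 centre on purpose and leaving the silyloxy centre untouched.

Step 5
Reactants: 7 [(tert-butyldimethylsilyl)oxy]acetaldehyde; 8 2-(triphenylphosphoranylidene)propanal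
Product: 9 (2E)-4-[(tert-butyldimethylsilyl)oxy]-2-methylbut-2-enal
Conditions: toluene, 80 °C
Reagents that add atoms: none
Why: Wittig reaction of a stabilised formyl ylide with the more electrophilic aliphatic aldehyde should give the E-trisubstituted enal, which is itself too unreactive to condense a second time.

Step 6
Reactants: 6 (4R)-4-[(tert-butyldimethylsilyl)oxy]-2,6,6-trimethylcyclohex-1-en-1-yl trifluoromethanesulfonate; 9 (2E)-4-[(tert-butyldimethylsilyl)oxy]-2-methylbut-2-enal
Product: 11 (2E)-4-[(tert-butyldimethylsilyl)oxy]-1-[(4R)-4-[(tert-butyldimethylsilyl)oxy]-2,6,6-trimethylcyclohex-1-en-1-yl]-2-methylbut-2-en-1-ol (both C7 epimers), via alkenylchromium dichloride 10 (not isolated)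
Conditions: CrCl2 (4 equiv), NiCl2 (2 mol %), DMF, rt
Reagents that add atoms: none
Why: Nozaki–Hiyama–Kishi reaction, in which zerovalent nickel formed in the flask inserts into the C–OTf bond, transmetalation to trivalent chromium gives 10, and this adds 1,2 to the enal to form the hindered C6–C7 bond; the new carbinol centre is uncontrolled and is removed in step 7.

Step 7
Reactants: 11 (2E)-4-[(tert-butyldimethylsilyl)oxy]-1-[(4R)-4-[(tert-butyldimethylsilyl)oxy]-2,6,6-trimethylcyclohex-1-en-1-yl]-2-methylbut-2-en-1-ol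
Product: 12 (2E)-4-[(tert-butyldimethylsilyl)oxy]-1-[(4R)-4-[(tert-butyldimethylsilyl)oxy]-2,6,6-trimethylcyclohex-1-en-1-yl]-2-methylbut-2-en-1-one
Conditions: MnO2 (activated, excess), CH2Cl2, rt
Reagents that add atoms: none
Why: Allylic oxidation with MnO2 should convert the doubly allylic carbinol into the cross-conjugated ketone without affecting the silyl ethers or the C9=C10 geometry.

Step 8
Reactants: 12 (2E)-4-[(tert-butyldimethylsilyl)oxy]-1-[(4R)-4-[(tert-butyldimethylsilyl)oxy]-2,6,6-trimethylcyclohex-1-en-1-yl]-2-methylbut-2-en-1-one; 13 trimethylsilyldiazomethane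
Product: 18 tert-butyl{[(2E)-5-[(4R)-4-[(tert-butyldimethylsilyl)oxy]-2,6,6-trimethylcyclohex-1-en-1-yl]-3-methylpent-2-en-4-yn-1-yl]oxy}dimethylsilane, via lithiated trimethylsilyldiazomethane 14 (not isolated), via lithium alkoxide adduct 15 (not isolated), via diazoalkene 16 (not isolated), via alkylidene carbene 17 (not isolated)
Conditions: Me3SiCHN2 (1.5 equiv), n-BuLi (1.4 equiv), THF, −78 °C; then 12, −78 °C → rt
Reagents that add atoms: none
Why: Reagent 14 adds 1,2 to the C7 carbonyl to give alkoxide 15, Peterson-type loss of Me3SiOLi gives diazoalkene 16, and loss of N2 gives alkylidene carbene 17, in which a 1,2-shift of an alkenyl group from C7 to the carbene carbon creates the C7≡C8 triple bond and the C8–C9 bond. This is the Colvin rearrangement, a Fritsch–Buttenberg–Wiechell-type shift established for ketones whose migrating groups are sp2 carbons. No ring is closed and no stereocentre is formed; the C3 centre and the C9=C10 E geometry are spectators. The step needs 1,2-addition rather than conjugate addition, which the substrate secures because the carbonyl is twisted out of conjugation by the C1 gem-dimethyl, C5 methyl and C9 methyl groups, C5 is fully substituted and the small linear nucleophile reaches C7 more easily than C10. It also needs migration rather than C–H insertion: both carbene substituents are alkenyl groups of high migratory aptitude, either shift gives the same enyne, and the E geometry holds the C11 hydrogens out of reach, leaving only slower insertion into methyl C–H bonds as competition.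

Step 9
Reactants: 18 tert-butyl{[(2E)-5-[(4R)-4-[(tert-butyldimethylsilyl)oxy]-2,6,6-trimethylcyclohex-1-en-1-yl]-3-methylpent-2-en-4-yn-1-yl]oxy}dimethylsilane
Product: 19 (2E)-5-[(4R)-4-hydroxy-2,6,6-trimethylcyclohex-1-en-1-yl]-3-methylpent-2-en-4-yn-1-ol
Conditions: Bu4NF, THF, rt
Reagents that add atoms: none
Why: Fluoride-mediated desilylation removes both identical silyl ethers in one operation, so no selective deprotection is required, and the enyne is inert to fluoride.

Step 10
Reactants: 19 (2E)-5-[(4R)-4-hydroxy-2,6,6-trimethylcyclohex-1-en-1-yl]-3-methylpent-2-en-4-yn-1-ol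
Product: 20 [(2E)-5-[(4R)-4-hydroxy-2,6,6-trimethylcyclohex-1-en-1-yl]-3-methylpent-2-en-4-yn-1-yl]triphenylphosphonium bromide
Conditions: PPh3·HBr, MeOH, rt
Reagents that add atoms: triphenylphosphine hydrobromide, [Br-].[PH+](c1ccccc1)(c1ccccc1)c1ccccc1
Why: Allylic substitution with triphenylphosphine hydrobromide, in which only the primary allylic alcohol activated by the enyne is protonated and displaced by the phosphine while the secondary ring alcohol stays inert.

Step 11
Reactants: 20 [(2E)-5-[(4R)-4-hydroxy-2,6,6-trimethylcyclohex-1-en-1-yl]-3-methylpent-2-en-4-yn-1-yl]triphenylphosphonium bromide; 21 (2E,4E,6E)-2,7-dimethylocta-2,4,6-trienedial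
Product: 23 (2E,4E,6E,8E,10E)-13-[(4R)-4-hydroxy-2,6,6-trimethylcyclohex-1-en-1-yl]-2,7,11-trimethyltrideca-2,4,6,8,10-pentaen-12-ynal, via phosphorus ylide 22 (not isolated)
Conditions: NaOMe, MeOH/CH2Cl2, 0 °C → rt, 21 in threefold excess, slow addition of 20; then EtOAc, 60 °C, dark
Reagents that add atoms: none
Why: Wittig reaction of allylic ylide 22 with an excess of the symmetrical dialdehyde should give mainly the product of one condensation at C11=C12, and the hindered 11Z isomer formed alongside should convert thermally into the 11E isomer.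

Step 12
Reactants: 24 β-cyclocitral
Product: 25 β-cyclogeraniol
Conditions: NaBH4, MeOH, 0 °C
Reagents that add atoms: none
Why: Borohydride 1,2-reduction of the enal, whose fully substituted β-carbon rules out conjugate reduction.

Step 13
Reactants: 25 β-cyclogeraniol
Product: 26 [(1S,6S)-2,2,6-trimethyl-7-oxabicyclo[4.1.0]heptan-1-yl]methanol
Conditions: Ti(Oi-Pr)4, L-(+)-diethyl tartrate, t-BuOOH, 4 Å molecular sieves, CH2Cl2, −20 °C
Reagents that add atoms: tert-butyl hydroperoxide, CC(C)(C)OO
Why: Katsuki–Sharpless asymmetric epoxidation, in which the titanium tartrate complex delivers oxygen to one face of the allylic alcohol; L-(+)-tartrate should give the (1S,6S) epoxide by the same facial preference that takes geraniol to its (2S,3S) epoxide, setting both ring B centres by reagent control.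

Step 14
Reactants: 26 [(1S,6S)-2,2,6-trimethyl-7-oxabicyclo[4.1.0]heptan-1-yl]methanol
Product: 27 (1R,6S)-2,2,6-trimethyl-7-oxabicyclo[4.1.0]heptane-1-carbaldehyde
Conditions: Dess–Martin periodinane, NaHCO3, CH2Cl2, 0 °C → rt
Reagents that add atoms: none
Why: Dess–Martin oxidation under buffered conditions should give the non-enolisable epoxy aldehyde without opening the epoxide (the descriptor at C1 changes only because the priorities change).

Step 15
Reactants: 27 (1R,6S)-2,2,6-trimethyl-7-oxabicyclo[4.1.0]heptane-1-carbaldehyde; 28 diethyl (2-oxopropyl)phosphonate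
Product: 30 (3E)-4-[(1R,6S)-2,2,6-trimethyl-7-oxabicyclo[4.1.0]heptan-1-yl]but-3-en-2-one, via sodium phosphonate anion 29 (not isolated)
Conditions: NaH, THF, 0 °C → rt
Reagents that add atoms: none
Why: Horner–Wadsworth–Emmons reaction of the stabilised keto phosphonate anion with the non-enolisable aldehyde should give the E-enone (C7′=C8′), the epoxide being stable to base.

Step 16
Reactants: 30 (3E)-4-[(1R,6S)-2,2,6-trimethyl-7-oxabicyclo[4.1.0]heptan-1-yl]but-3-en-2-one
Product: 31 (3E)-4-[(1R,2R)-1,2-dihydroxy-2,6,6-trimethylcyclohexyl]but-3-en-2-one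
Conditions: HClO4 (cat.), THF/H2O, 0 °C → rt
Reagents that add atoms: water, O
Why: Acid-catalysed anti hydrolysis of the epoxide, in which water attacks the protonated epoxide at C5′ with inversion because C6′ is shielded by the gem-dimethyl group and its ionisation is disfavoured by the conjugated enone, so the C6′ oxygen is retained and the trans (5′R,6′R) diol results.

Step 17
Reactants: 31 (3E)-4-[(1R,2R)-1,2-dihydroxy-2,6,6-trimethylcyclohexyl]but-3-en-2-one; 32 vinylmagnesium bromide
Product: 33 (1R,2R)-1-[(1E)-3-hydroxy-3-methylpenta-1,4-dien-1-yl]-2,6,6-trimethylcyclohexane-1,2-diol (both C9′ epimers)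
Conditions: THF, −20 → 0 °C, 4 equiv of 32; then aq. NH4Cl
Reagents that add atoms: none
Why: Grignard 1,2-addition to the methyl ketone, after the two tertiary hydroxyl groups have consumed two equivalents of reagent, gives the divinyl carbinol whose new centre is of no consequence because it is ionised in step 18.

Step 18
Reactants: 33 (1R,2R)-1-[(1E)-3-hydroxy-3-methylpenta-1,4-dien-1-yl]-2,6,6-trimethylcyclohexane-1,2-diol
Product: 34 [(2E,4E)-5-[(1R,2R)-1,2-dihydroxy-2,6,6-trimethylcyclohexyl]-3-methylpenta-2,4-dien-1-yl]triphenylphosphonium bromide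
Conditions: PPh3·HBr, MeOH, 0 °C → rt; crystallisation
Reagents that add atoms: triphenylphosphine hydrobromide, [Br-].[PH+](c1ccccc1)(c1ccccc1)c1ccccc1
Why: Allylic transposition with triphenylphosphine hydrobromide, in which the doubly allylic tertiary carbinol ionises to a pentadienyl cation that the phosphine captures at the unhindered terminus C11′ to give the conjugated primary salt, expected mainly as the 9′E isomer, while the less stabilised ring carbinols should not ionise.

Step 19
Reactants: 23 (2E,4E,6E,8E,10E)-13-[(4R)-4-hydroxy-2,6,6-trimethylcyclohex-1-en-1-yl]-2,7,11-trimethyltrideca-2,4,6,8,10-pentaen-12-ynal; 34 [(2E,4E)-5-[(1R,2R)-1,2-dihydroxy-2,6,6-trimethylcyclohexyl]-3-methylpenta-2,4-dien-1-yl]triphenylphosphonium bromide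
Product: 36 (3R,5′R,6′R)-7,8-didehydro-5′,6′-dihydro-β,β-carotene-3,5′,6′-triol (all-E), via phosphorus ylide 35 (not isolated)
Conditions: NaOMe, MeOH/CH2Cl2, rt, dark, argon; then EtOAc, 60 °C
Reagents that add atoms: none
Why: Wittig reaction of ylide 35 with the C25 aldehyde forms the C11′=C12′ bond, the free hydroxyl groups being tolerated by methoxide, and the hindered 11′Z isomer should equilibrate thermally to the all-E target.

Compound list
1 | ketoisophorone (2,6,6-trimethylcyclohex-2-ene-1,4-dione) | CC1=CC(=O)CC(C)(C)C1=O | starting material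
2 | (6R)-2,2,6-trimethylcyclohexane-1,4-dione | CC1(C)CC(=O)C[C@@H](C)C1=O | intermediate
3 | (4R,6R)-4-hydroxy-2,2,6-trimethylcyclohexan-1-one | CC1(C)C[C@H](O)C[C@@H](C)C1=O | intermediate
4 | (4R,6R)-4-[(tert-butyldimethylsilyl)oxy]-2,2,6-trimethylcyclohexan-1-one | CC1(C)C[C@H](O[Si](C)(C)C(C)(C)C)C[C@@H](C)C1=O | intermediate
5 | lithium (4R)-4-[(tert-butyldimethylsilyl)oxy]-2,6,6-trimethylcyclohex-1-en-1-olate (not isolated) | CC1=C(O[Li])C(C)(C)C[C@H](O[Si](C)(C)C(C)(C)C)C1 | intermediate
6 | (4R)-4-[(tert-butyldimethylsilyl)oxy]-2,6,6-trimethylcyclohex-1-en-1-yl trifluoromethanesulfonate | CC1=C(OS(=O)(=O)C(F)(F)F)C(C)(C)C[C@H](O[Si](C)(C)C(C)(C)C)C1 | intermediate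
7 | [(tert-butyldimethylsilyl)oxy]acetaldehyde | O=CCO[Si](C)(C)C(C)(C)C | starting material
8 | 2-(triphenylphosphoranylidene)propanal | CC(C=O)=P(c1ccccc1)(c1ccccc1)c1ccccc1 | starting material
9 | (2E)-4-[(tert-butyldimethylsilyl)oxy]-2-methylbut-2-enal | O=C/C(C)=C/CO[Si](C)(C)C(C)(C)C | intermediate
10 | [(4R)-4-[(tert-butyldimethylsilyl)oxy]-2,6,6-trimethylcyclohex-1-en-1-yl]chromium dichloride (not isolated) | CC1=C([Cr](Cl)Cl)C(C)(C)C[C@H](O[Si](C)(C)C(C)(C)C)C1 | intermediate
11 | (2E)-4-[(tert-butyldimethylsilyl)oxy]-1-[(4R)-4-[(tert-butyldimethylsilyl)oxy]-2,6,6-trimethylcyclohex-1-en-1-yl]-2-methylbut-2-en-1-ol (both C7 epimers) | CC1=C(C(O)/C(C)=C/CO[Si](C)(C)C(C)(C)C)C(C)(C)C[C@H](O[Si](C)(C)C(C)(C)C)C1 | intermediate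
12 | (2E)-4-[(tert-butyldimethylsilyl)oxy]-1-[(4R)-4-[(tert-butyldimethylsilyl)oxy]-2,6,6-trimethylcyclohex-1-en-1-yl]-2-methylbut-2-en-1-one (ring A C14 dienone) | CC1=C(C(=O)/C(C)=C/CO[Si](C)(C)C(C)(C)C)C(C)(C)C[C@H](O[Si](C)(C)C(C)(C)C)C1 | intermediate
13 | trimethylsilyldiazomethane | C[Si](C)(C)C=[N+]=[N-] | starting material
14 | lithio(trimethylsilyl)diazomethane (not isolated) | [Li]C(=[N+]=[N-])[Si](C)(C)C | intermediate
15 | lithium alkoxide from addition of 14 to C7 of 12 (not isolated, both C7 epimers) | CC1=C(C(O[Li])(C(=[N+]=[N-])[Si](C)(C)C)/C(C)=C/CO[Si](C)(C)C(C)(C)C)C(C)(C)C[C@H](O[Si](C)(C)C(C)(C)C)C1 | intermediate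
16 | diazoalkene C7=C8=N2 formed from 15 by loss of Me3SiOLi (not isolated) | CC1=C(C(=C=[N+]=[N-])/C(C)=C/CO[Si](C)(C)C(C)(C)C)C(C)(C)C[C@H](O[Si](C)(C)C(C)(C)C)C1 | intermediate
17 | alkylidene carbene at C8 formed from 16 by loss of N2 (not isolated) | CC1=C(C(=[C])/C(C)=C/CO[Si](C)(C)C(C)(C)C)C(C)(C)C[C@H](O[Si](C)(C)C(C)(C)C)C1 | intermediate
18 | tert-butyl{[(2E)-5-[(4R)-4-[(tert-butyldimethylsilyl)oxy]-2,6,6-trimethylcyclohex-1-en-1-yl]-3-methylpent-2-en-4-yn-1-yl]oxy}dimethylsilane (acetylenic ring A C15 unit) | CC1=C(C#C/C(C)=C/CO[Si](C)(C)C(C)(C)C)C(C)(C)C[C@H](O[Si](C)(C)C(C)(C)C)C1 | intermediate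
19 | (2E)-5-[(4R)-4-hydroxy-2,6,6-trimethylcyclohex-1-en-1-yl]-3-methylpent-2-en-4-yn-1-ol | CC1=C(C#C/C(C)=C/CO)C(C)(C)C[C@H](O)C1 | intermediate
20 | [(2E)-5-[(4R)-4-hydroxy-2,6,6-trimethylcyclohex-1-en-1-yl]-3-methylpent-2-en-4-yn-1-yl]triphenylphosphonium bromide | CC1=C(C#C/C(C)=C/C[P+](c2ccccc2)(c2ccccc2)c2ccccc2)C(C)(C)C[C@H](O)C1.[Br-] | intermediate
21 | (2E,4E,6E)-2,7-dimethylocta-2,4,6-trienedial | O=C/C(C)=C/C=C/C=C(C)/C=O | starting material
22 | ylide of 20 (not isolated) | CC1=C(C#C/C(C)=C/C=P(c2ccccc2)(c2ccccc2)c2ccccc2)C(C)(C)C[C@H](O)C1 | intermediate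
23 | (2E,4E,6E,8E,10E)-13-[(4R)-4-hydroxy-2,6,6-trimethylcyclohex-1-en-1-yl]-2,7,11-trimethyltrideca-2,4,6,8,10-pentaen-12-ynal (C25 aldehyde) | CC1=C(C#C/C(C)=C/C=C/C(C)=C/C=C/C=C(C)/C=O)C(C)(C)C[C@H](O)C1 | intermediate
24 | β-cyclocitral (2,6,6-trimethylcyclohex-1-ene-1-carbaldehyde) | CC1=C(C=O)C(C)(C)CCC1 | starting material
25 | β-cyclogeraniol ((2,6,6-trimethylcyclohex-1-en-1-yl)methanol) | CC1=C(CO)C(C)(C)CCC1 | intermediate
26 | [(1S,6S)-2,2,6-trimethyl-7-oxabicyclo[4.1.0]heptan-1-yl]methanol | C[C@]12CCCC(C)(C)[C@@]1(CO)O2 | intermediate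
27 | (1R,6S)-2,2,6-trimethyl-7-oxabicyclo[4.1.0]heptane-1-carbaldehyde | C[C@]12CCCC(C)(C)[C@@]1(C=O)O2 | intermediate
28 | diethyl (2-oxopropyl)phosphonate | CCOP(=O)(CC(C)=O)OCC | starting material
29 | sodium salt of 28 (not isolated) | [Na+].CCOP(=O)(OCC)[CH-]C(C)=O | intermediate
30 | (3E)-4-[(1R,6S)-2,2,6-trimethyl-7-oxabicyclo[4.1.0]heptan-1-yl]but-3-en-2-one | C[C@]12CCCC(C)(C)[C@@]1(/C=C/C(C)=O)O2 | intermediate
31 | (3E)-4-[(1R,2R)-1,2-dihydroxy-2,6,6-trimethylcyclohexyl]but-3-en-2-one | CC(=O)/C=C/[C@@]1(O)C(C)(C)CCC[C@@]1(C)O | intermediate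
32 | vinylmagnesium bromide | C=C[Mg]Br | starting material
33 | (1R,2R)-1-[(1E)-3-hydroxy-3-methylpenta-1,4-dien-1-yl]-2,6,6-trimethylcyclohexane-1,2-diol (both C9′ epimers) | C=CC(C)(O)/C=C/[C@@]1(O)C(C)(C)CCC[C@@]1(C)O | intermediate
34 | [(2E,4E)-5-[(1R,2R)-1,2-dihydroxy-2,6,6-trimethylcyclohexyl]-3-methylpenta-2,4-dien-1-yl]triphenylphosphonium bromide | C(/C=C(C)/C=C/[C@@]1(O)C(C)(C)CCC[C@@]1(C)O)[P+](c1ccccc1)(c1ccccc1)c1ccccc1.[Br-] | intermediate
35 | ylide of 34 (not isolated) | C(/C=C(C)/C=C/[C@@]1(O)C(C)(C)CCC[C@@]1(C)O)=P(c1ccccc1)(c1ccccc1)c1ccccc1 | intermediate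
36 | (3R,5′R,6′R)-7,8-didehydro-5′,6′-dihydro-β,β-carotene-3,5′,6′-triol (all-E; CNP0289733.1) | CC1=C(C#C/C(C)=C/C=C/C(C)=C/C=C/C=C(C)/C=C/C=C(C)/C=C/[C@@]2(O)C(C)(C)CCC[C@@]2(C)O)C(C)(C)C[C@H](O)C1 | target

Total step count: 19. Longest linear sequence: 11 steps (steps 1–4, 6–11 and 19).

Steps most likely to fail

Step 8. The lithiated reagent may deprotonate the dienone (at C11, C4 or the C5 methyl group) in place of adding to it. It may also attack the chain enone, or the carbene may insert into a methyl C–H bond faster than it rearranges. The fallback sets out from triflate 6 and comes back at 18. Commercial (2E)-3-methylpent-2-en-4-yn-1-ol is silylated with TBSCl and imidazole to tert-butyldimethyl{[(2E)-3-methylpent-2-en-4-yn-1-yl]oxy}silane F1. Sonogashira coupling of F1 with 6 (Pd(PPh3)4, CuI, Et3N, DMF, rt) joins C6 to the preformed alkyne and gives 18 directly, so steps 6–8 are not needed.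

Step 16. Opening of the epoxide at the wrong carbon, or through an open cation, would erode enantiomeric purity, and acid-induced rearrangement (ring contraction, elimination) may compete with hydration. The fallback sets out from epoxy alcohol 26 and comes back at 31. Here the hydrolysis is done before the chain is attached, where the hydroxymethyl group deactivates C6′ and no conjugated system is present. Dilute HClO4 in THF/H2O opens 26 at C5′ with inversion to (1S,2R)-1-(hydroxymethyl)-2,6,6-trimethylcyclohexane-1,2-diol F2. Oxidation of the primary alcohol with SO3·pyridine, DMSO and i-Pr2NEt gives (1R,2R)-1,2-dihydroxy-2,6,6-trimethylcyclohexane-1-carbaldehyde F3. A Wittig reaction with commercial 1-(triphenylphosphoranylidene)propan-2-one in toluene at 80 °C, under neutral conditions that avoid retro-aldol cleavage, then gives 31.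

Step 18. Ionisation of the tertiary allylic ring carbinol, or loss of geometric purity at C9′=C10′ during the cationic transposition, may lower the quality of the salt. The fallback sets out from 31, replaces steps 17 and 18 and comes back at 34. A Horner–Wadsworth–Emmons reaction of 31 with triethyl phosphonoacetate (NaH, THF) gives ethyl (2E,4E)-5-[(1R,2R)-1,2-dihydroxy-2,6,6-trimethylcyclohexyl]-3-methylpenta-2,4-dienoate F4, separated from its 2Z isomer. Reduction with i-Bu2AlH gives (1R,2R)-1-[(1E,3E)-5-hydroxy-3-methylpenta-1,3-dien-1-yl]-2,6,6-trimethylcyclohexane-1,2-diol F5. Appel bromination of the primary alcohol (CBr4, PPh3, −20 °C) gives (1R,2R)-1-[(1E,3E)-5-bromo-3-methylpenta-1,3-dien-1-yl]-2,6,6-trimethylcyclohexane-1,2-diol F6. Displacement with PPh3 in EtOAc then gives 34 without a cationic intermediate.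

Further compounds
F1 | step 8 | tert-butyldimethyl{[(2E)-3-methylpent-2-en-4-yn-1-yl]oxy}silane | C#C/C(C)=C/CO[Si](C)(C)C(C)(C)C
F2 | step 16 | (1S,2R)-1-(hydroxymethyl)-2,6,6-trimethylcyclohexane-1,2-diol | OC[C@@]1(O)C(C)(C)CCC[C@@]1(C)O
F3 | step 16 | (1R,2R)-1,2-dihydroxy-2,6,6-trimethylcyclohexane-1-carbaldehyde | O=C[C@@]1(O)C(C)(C)CCC[C@@]1(C)O
F4 | step 18 | ethyl (2E,4E)-5-[(1R,2R)-1,2-dihydroxy-2,6,6-trimethylcyclohexyl]-3-methylpenta-2,4-dienoate | CCOC(=O)/C=C(C)/C=C/[C@@]1(O)C(C)(C)CCC[C@@]1(C)O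
F5 | step 18 | (1R,2R)-1-[(1E,3E)-5-hydroxy-3-methylpenta-1,3-dien-1-yl]-2,6,6-trimethylcyclohexane-1,2-diol | OC/C=C(C)/C=C/[C@@]1(O)C(C)(C)CCC[C@@]1(C)O
F6 | step 18 | (1R,2R)-1-[(1E,3E)-5-bromo-3-methylpenta-1,3-dien-1-yl]-2,6,6-trimethylcyclohexane-1,2-diol | BrC/C=C(C)/C=C/[C@@]1(O)C(C)(C)CCC[C@@]1(C)O
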